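**Route plan**

- Retrosynthesis: the two angelate C–O bonds (C6, C10), the C8–O and C9–O bonds (osmylation of a C8=C9 enone) and the C10–H bond are cut first, which exposes a trans-fused 5-7 aldol.
- Enabling feature: C4(OH)(iPr)–C5(H)–C6(=O) is an aldol unit across the ring fusion, with the quaternary, methyl-bearing C1 bonded to C5. Cutting C1–C5 and rejoining C1 to C6 (retro-semipinacol) turns the cyclopentane (C1–C5) and the cycloheptane (C1, C5–C10) into a cis-decalin 2,3-epoxy alcohol.
- The decalin is cut at the ring–isopropyl bond (cross-coupling), at the epoxide C–O bonds and at the two C–C bonds of a Robinson annulation, back to 5-methylcyclohexane-1,3-dione, iodomethane and methyl vinyl ketone.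
- Forward: the cyclohexanedione ring is bought, the second six-membered ring closes by proline-mediated aldol condensation, one 1,2-shift converts 6-6 into 5-7, and enone, diol and esters are added to the seven-membered ring last.
- Stereochemistry: C1 from the D-proline desymmetrisation; C4 and C5 from a β-epoxide (relayed from C1 by enone epoxidation and hydroxyl-directed epoxidation) through the stereospecific shift; C6 by hydroxyl-directed hydride; C8 and C9 by osmylation anti to the C1 methyl; C10 by hydride anti to the acetonide; the Z-alkenes come with angelic acid.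

Key step: step 10

Remark on numbering: from step 10 on, daucane numbering is used for the 5-7 bicycle (C1 methyl-bearing fusion carbon, C2 and C3 cyclopentane methylenes, C4 isopropyl carbinol, C5 fusion CH, C6 to C10 around the seven-membered ring with C10 next to C1; methyls on C1 and C8). All such compounds are trans-fused with 1β-methyl, 5α-H and 4α-isopropyl. Before step 10 the naphthalene numbering of the decalin is used (C8a methyl-bearing fusion carbon, C4a the other fusion carbon, C1 the ketal carbon, C3 the methyl-bearing CH). The shift maps C8a, C4a, C5, C6, C7, C8, C1, C2, C3, C4 onto C1, C6, C5, C4, C3, C2, C10, C9, C8, C7. β is the face of the angular methyl, α the opposite face.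

Assumption: the secondary methyl-bearing carbon (decalin C3, later C8) is carried as both epimers and left undefined in structures 4 to 21, because step 14 makes it trigonal. The epimers may instead be separated after step 3; the enantiomeric purity reached in step 3 would be checked there and, if needed, raised by crystallisation.

**Route**

Step 1
Reactants: 1 5-methylcyclohexane-1,3-dione
Product: 2 2,5-dimethylcyclohexane-1,3-dione
Conditions: MeI, KOH, H2O–MeOH, 65 °C
Reagents that add atoms: iodomethane, CI
Why: C-alkylation of the 1,3-dione enolate at the doubly activated C2 is the standard route to 2-alkylcyclohexane-1,3-diones, and no stereocentre is created.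

Step 2
Reactants: 2 2,5-dimethylcyclohexane-1,3-dione; 3 methyl vinyl ketone
Product: 4 2,5-dimethyl-2-(3-oxobutyl)cyclohexane-1,3-dione (cis and trans isomers; both achiral)
Conditions: Et3N (cat.), EtOAc, rt
Reagents that add atoms: none
Why: Michael addition of the dione enolate to the enone builds the quaternary carbon, and each diastereomer keeps a mirror plane through C2 and C5, so no absolute configuration is fixed yet.

Step 3
Reactants: 4 2,5-dimethyl-2-(3-oxobutyl)cyclohexane-1,3-dione
Product: 6 (8aR)-3,8a-dimethyl-3,4,8,8a-tetrahydronaphthalene-1,6(2H,7H)-dione (both C3 epimers), via cis-ketol 5 (not isolated)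
Conditions: D-proline (20 mol %), DMSO, rt
Reagents that add atoms: none
Why: Hajos–Parrish–Eder–Sauer–Wiechert reaction, in which the D-proline enamine of the side-chain ketone adds to one of the two enantiotopic ring carbonyls through the hydrogen-bonded transition state and ketol 5 dehydrates in the flask, so that C8a is set as R (mirror image of the L-proline outcome) for either C3 epimer.

Step 4
Reactants: 6 (8aR)-3,8a-dimethyl-3,4,8,8a-tetrahydronaphthalene-1,6(2H,7H)-dione
Product: 7 (8aR)-1,1-ethylenedioxy-3,8a-dimethyl-1,2,3,4,8,8a-hexahydronaphthalen-6(7H)-one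
Conditions: ethylene glycol, p-TsOH·H2O, 4 Å MS, rt
Reagents that add atoms: ethylene glycol, OCCO
Why: acid-catalysed acetalisation is selective for the saturated C1 ketone because the enone carbonyl is deactivated by conjugation, as established for the parent Wieland–Miescher ketone, and no stereocentre is affected.

Step 5
Reactants: 7 (8aR)-1,1-ethylenedioxy-3,8a-dimethyl-1,2,3,4,8,8a-hexahydronaphthalen-6(7H)-one
Product: 8 4aβ,5β-epoxy-1,1-ethylenedioxy-3,8aβ-dimethyldecalin-6-one (oxirane cis to the angular methyl)
Conditions: 30% aq. H2O2, NaOH, MeOH, 0 °C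
Reagents that add atoms: hydrogen peroxide, OO
Why: Weitz–Scheffer epoxidation, in which hydroperoxide adds axially to C4a on the face of the angular methyl and the enolate closes the oxirane, the course known for angularly methylated octalenones and steroidal 4-en-3-ones, so C4a and C5 are set β under control of C8a.

Step 6
Reactants: 8 4aβ,5β-epoxy-1,1-ethylenedioxy-3,8aβ-dimethyldecalin-6-one
Product: 10 4aβ,5β-epoxy-1,1-ethylenedioxy-3,8aβ-dimethyl-6,7-dehydrodecalin-6-yl trifluoromethanesulfonate (enol triflate), via potassium enolate 9 (not isolated)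
Conditions: KN(SiMe3)2, THF, −78 °C; then PhNTf2, −78 → 0 °C
Reagents that add atoms: N-phenylbis(trifluoromethanesulfonimide), O=S(=O)(N(c1ccccc1)S(=O)(=O)C(F)(F)F)C(F)(F)F
Why: kinetic enolisation can only take place towards C7 because the other alpha carbon is the oxirane CH, and O-sulfonylation of the enolate with PhNTf2 is the standard enol triflate synthesis, with no stereocentre touched.

Step 7
Reactants: 10 4aβ,5β-epoxy-1,1-ethylenedioxy-3,8aβ-dimethyl-6,7-dehydrodecalin-6-yl trifluoromethanesulfonate; 11 isopropylzinc bromide
Product: 12 4aβ,5β-epoxy-1,1-ethylenedioxy-6-isopropyl-3,8aβ-dimethyl-6,7-dehydrodecalin (vinyl epoxide)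
Conditions: PdCl2(dppf) (5 mol %), THF, rt
Reagents that add atoms: none
Why: Negishi coupling of an alkenyl triflate with a secondary alkylzinc halide, for which the wide-bite-angle ferrocenyl diphosphine speeds reductive elimination over β-hydride elimination so that the isopropyl group is transferred unrearranged, while the organozinc leaves epoxide and acetal untouched and no stereocentre is formed.

Step 8
Reactants: 12 4aβ,5β-epoxy-1,1-ethylenedioxy-6-isopropyl-3,8aβ-dimethyl-6,7-dehydrodecalin
Product: 13 cis-fused 1,1-ethylenedioxy-6-isopropyl-3,8aβ-dimethyl-5,6-dehydrodecalin-4aβ-ol (tertiary allylic alcohol)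
Conditions: SmI2, THF–MeOH, −78 °C
Reagents that add atoms: none
Why: reductive opening of a vinyl epoxide by two single-electron transfers, in which the allylic C5–O bond breaks and the allylsamarium intermediate is protonated at the remote terminus C7, so the double bond moves to C5=C6 and the oxygen stays on C4a with its β configuration.

Step 9
Reactants: 13 cis-fused 1,1-ethylenedioxy-6-isopropyl-3,8aβ-dimethyl-5,6-dehydrodecalin-4aβ-ol
Product: 14 cis-fused 5β,6β-epoxy-1,1-ethylenedioxy-6α-isopropyl-3,8aβ-dimethyldecalin-4aβ-ol (syn epoxy alcohol)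
Conditions: VO(acac)2 (cat.), t-BuOOH, CH2Cl2, 0 °C → rt
Reagents that add atoms: tert-butyl hydroperoxide, CC(C)(C)OO
Why: hydroxyl-directed epoxidation, in which the vanadium alkoxide of the tertiary allylic alcohol delivers the peroxide oxygen to the alkene face that carries the hydroxyl, which sets C5 and C6 β.

Step 10
Reactants: 14 cis-fused 5β,6β-epoxy-1,1-ethylenedioxy-6α-isopropyl-3,8aβ-dimethyldecalin-4aβ-ol
Product: 17 10,10-ethylenedioxy-4β-hydroxydaucan-6-one (trans-fused aldol), via aluminium alkoxide 15 (not isolated), via aluminium aldolate 16 (not isolated)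
Conditions: Me2AlCl (1.2 equiv), CH2Cl2, −78 → −30 °C; then aq. potassium sodium tartrate, 0 °C
Reagents that add atoms: none
Why: Proposed new method: Me2AlCl converts the tertiary hydroxyl into the chloro(methyl)aluminium alkoxide 15, whose metal also binds the syn epoxide oxygen, and within this chelate the quaternary C1 (decalin C8a) shifts from C6 to C5 at the rear of the breaking C5–O bond while the alkoxide collapses to the C6 ketone and the epoxide oxygen stays on C4 as the alkoxide of aldolate 16. The closest known reaction type is the Lewis-acid semipinacol rearrangement of 2,3-epoxy alcohols to aldols, which includes contraction of 1-substituted 2,3-epoxycyclohexanols to 2-acylcyclopentanols; its use across a decalin ring fusion, with a secondary migration terminus and a tertiary distal epoxide carbon, has not been shown. The cyclopentane (C1–C5) is formed by ring contraction, that is by the 1,2-shift of C1 and not by a cyclisation, and the cycloheptanone (C1, C5–C10) by the matching one-carbon expansion of the neighbouring ring. C5 is set with inversion because C1 arrives anti to the leaving oxygen (hence H5 α and the trans fusion), C4 keeps the β oxygen of the epoxide (hydroxyl cis to the C1 methyl), C1 migrates with retention and C6 becomes trigonal. The step needs cleavage of the secondary C5–O bond and not of the tertiary C4–O bond, and migration of C1 and not of the C7 methylene that also sits on the carbinol: the alkoxide push can assist only C5–O cleavage, a single equivalent of a chelated aluminium centre at low temperature disfavours unassisted ionisation at C4, the five-membered chelate draws the two oxygens towards eclipse and so turns the C1–C6 bond towards the rear of C5, and the quaternary carbon is the better migrating group. The six-membered aluminium chelate of aldolate 16 holds the product against retro-aldol cleavage and dehydration until the cold, near-neutral work-up.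

Step 11
Reactants: 17 10,10-ethylenedioxy-4β-hydroxydaucan-6-one
Product: 18 10,10-ethylenedioxydaucane-4β,6α-diol
Conditions: Me4NBH(OAc)3, MeCN–AcOH, −30 °C
Reagents that add atoms: none
Why: Evans–Saksena directed reduction, in which the C4 hydroxyl exchanges onto boron and hydride is delivered within that boron ester to the β face of the C6 carbonyl, giving the 6α-alcohol (trans to the C4 hydroxyl), while the mildly acidic medium avoids retro-aldol cleavage and spares the dioxolane at this temperature.

Step 12
Reactants: 18 10,10-ethylenedioxydaucane-4β,6α-diol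
Product: 19 4β,6α-dihydroxydaucan-10-one
Conditions: PPTS, acetone–H2O, 55 °C
Reagents that add atoms: water, O
Why: acid-catalysed acetal hydrolysis frees the C10 ketone under conditions mild enough to leave the tertiary C4 carbinol intact, and no stereocentre is affected.

Step 13
Reactants: 19 4β,6α-dihydroxydaucan-10-one
Product: 20 4β,6α,10-tris(trimethylsilyloxy)dauc-9-ene (silyl enol ether carrying two silyl ethers)
Conditions: TMSOTf (3.5 equiv), Et3N, CH2Cl2, 0 °C
Reagents that add atoms: trimethylsilyl trifluoromethanesulfonate, C[Si](C)(C)OS(=O)(=O)C(F)(F)F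
Why: soft enolisation with a silyl triflate and an amine, which can only go towards C9 because C1 is quaternary, with silylation of both hydroxyls in the same operation (three silyl groups in all) to protect them during the oxidation, and no stereocentre is formed.

Step 14
Reactants: 20 4β,6α,10-tris(trimethylsilyloxy)dauc-9-ene
Product: 22 4β,6α-dihydroxydauc-8-en-10-one, via bis-silyl enone 21 (not isolated)
Conditions: Pd(OAc)2 (1.05 equiv), MeCN, rt; then 1 M HCl, THF, 0 °C
Reagents that add atoms: none
Why: Saegusa–Ito oxidation, in which the palladium enolate formed from the silyl enol ether undergoes β-hydride elimination from C8 (the only carbon that can supply the hydrogen) to give the C8=C9 enone, which makes C8 trigonal so that both methyl epimers converge, and dilute acid then cleaves the two silyl ethers.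

Step 15
Reactants: 22 4β,6α-dihydroxydauc-8-en-10-one
Product: 23 4β,6α,8α,9α-tetrahydroxydaucan-10-one (8β-methyl)
Conditions: K2OsO4·2H2O (5 mol %), NMO, citric acid, t-BuOH–H2O, rt
Reagents that add atoms: N-methylmorpholine N-oxide, C[N+]1([O-])CCOCC1; water, O
Why: catalytic syn-dihydroxylation by osmium tetroxide generated in the flask, accelerated by citric acid for the electron-poor alkene, which adds to the α face because the axial C1 methyl shields the β face of the C8=C9 bond, so the C8 and C9 oxygens are both α.

Step 16
Reactants: 23 4β,6α,8α,9α-tetrahydroxydaucan-10-one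
Product: 24 4β,6α-dihydroxy-8α,9α-(isopropylidenedioxy)daucan-10-one
Conditions: Me2C(OMe)2, PPTS, CH2Cl2, rt
Reagents that add atoms: 2,2-dimethoxypropane, COC(C)(C)OC
Why: acid-catalysed acetonide formation is selective for the cis-vicinal 8,9-diol (five-membered dioxolane) over the isolated C4 and C6 hydroxyls and shields the alpha-ketol from enolisation, with no stereocentre changed.

Step 17
Reactants: 24 4β,6α-dihydroxy-8α,9α-(isopropylidenedioxy)daucan-10-one
Product: 25 8α,9α-(isopropylidenedioxy)daucane-4β,6α,10α-triol
Conditions: NaBH4, MeOH, −20 °C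
Reagents that add atoms: none
Why: borohydride reduction of an alpha-alkoxy ketone, in which hydride attacks C10 anti to the C9–O bond (polar Felkin–Anh model) and away from the α-fused dioxolane, that is from the β face, which gives the 10α-alcohol cis to the C8 and C9 oxygens.

Step 18
Reactants: 25 8α,9α-(isopropylidenedioxy)daucane-4β,6α,10α-triol; 26 angelic acid ((Z)-2-methylbut-2-enoic acid), of which two molecules are incorporated
Product: 28 6α,10α-bis(angeloyloxy)-8α,9α-(isopropylidenedioxy)daucan-4β-ol, via mixed anhydride 27 (not isolated)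
Conditions: 26 (3 equiv), 2,4,6-trichlorobenzoyl chloride (3 equiv), Et3N, toluene, rt; then 25, 80 °C
Reagents that add atoms: angelic acid (second equivalent of 26), C/C=C(/C)C(=O)O
Why: Yamaguchi-type twofold esterification without a nucleophilic catalyst, in which each secondary hydroxyl takes one angeloyl group from a molecule of mixed anhydride 27 (used in excess so that both the C6 and the hindered C10 hydroxyl react) at the less hindered angeloyl carbonyl, the tertiary C4 hydroxyl stays free and, because nothing adds reversibly to the double bond, the Z geometry is kept, while the carbinol configurations are retained since only O–acyl bonds form.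

Step 19
Reactants: 28 6α,10α-bis(angeloyloxy)-8α,9α-(isopropylidenedioxy)daucan-4β-ol
Product: 29 6α,10α-bis(angeloyloxy)daucane-4β,8α,9α-triol (CNP0194216.1)
Conditions: AcOH–H2O (4:1), 40 °C
Reagents that add atoms: none
Why: acid-catalysed hydrolysis of the isopropylidene acetal in aqueous acetic acid frees the 8,9-diol under conditions that should neither cleave nor isomerise the angelates nor dehydrate the tertiary carbinols, and no stereocentre is touched.

**Compound list**

1 | 5-methylcyclohexane-1,3-dione | CC1CC(=O)CC(=O)C1 | starting material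
2 | 2,5-dimethylcyclohexane-1,3-dione | CC1CC(=O)C(C)C(=O)C1 | intermediate
3 | methyl vinyl ketone (but-3-en-2-one) | C=CC(C)=O | starting material
4 | 2,5-dimethyl-2-(3-oxobutyl)cyclohexane-1,3-dione (cis and trans, both achiral) | CC(=O)CCC1(C)C(=O)CC(C)CC1=O | intermediate
5 | cis-fused ketol: 4aβ-hydroxy-3,8aβ-dimethyldecalin-1,6-dione | O=C1CC(C)C[C@@]2(O)CC(=O)CC[C@@]12C | intermediate
6 | (8aR)-3,8a-dimethyl-3,4,8,8a-tetrahydronaphthalene-1,6(2H,7H)-dione | O=C1CC(C)CC2=CC(=O)CC[C@@]12C | intermediate
7 | (8aR)-1,1-ethylenedioxy-3,8a-dimethyl-1,2,3,4,8,8a-hexahydronaphthalen-6(7H)-one | CC1CC2=CC(=O)CC[C@@]2(C)C3(C1)OCCO3 | intermediate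
8 | 4aβ,5β-epoxy-1,1-ethylenedioxy-3,8aβ-dimethyldecalin-6-one | CC1C[C@]23O[C@@H]3C(=O)CC[C@@]2(C)C4(C1)OCCO4 | intermediate
9 | potassium enolate of 8 (C6–O, C6=C7) | CC1C[C@]23O[C@@H]3C([O-])=CC[C@@]2(C)C4(C1)OCCO4.[K+] | intermediate
10 | enol triflate of 8 (6-triflyloxy, C6=C7, 4aβ,5β-epoxide) | CC1C[C@]23O[C@@H]3C(OS(=O)(=O)C(F)(F)F)=CC[C@@]2(C)C4(C1)OCCO4 | intermediate
11 | isopropylzinc bromide | CC(C)[Zn]Br | starting material
12 | vinyl epoxide: 4aβ,5β-epoxy-6-isopropyl, C6=C7, C1 dioxolane | CC1C[C@]23O[C@@H]3C(C(C)C)=CC[C@@]2(C)C4(C1)OCCO4 | intermediate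
13 | cis-decalin allylic alcohol: 4aβ-OH, C5=C6, 6-isopropyl, C1 dioxolane | CC1C[C@@]2(O)C=C(C(C)C)CC[C@@]2(C)C3(C1)OCCO3 | intermediate
14 | syn epoxy alcohol: 4aβ-OH, 5β,6β-epoxide, 6α-isopropyl, 8aβ-methyl, C1 dioxolane | CC1C[C@@]2(O)[C@@H]3O[C@]3(C(C)C)CC[C@@]2(C)C4(C1)OCCO4 | intermediate
15 | chloro(methyl)aluminium alkoxide of 14 | CC1C[C@@]2(O[Al](C)Cl)[C@@H]3O[C@]3(C(C)C)CC[C@@]2(C)C4(C1)OCCO4 | intermediate
16 | chloro(methyl)aluminium aldolate of 17 (aluminium on the C4 oxygen) | O=C1CC(C)CC2(OCCO2)[C@]3(C)CC[C@](O[Al](C)Cl)(C(C)C)[C@@H]13 | intermediate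
17 | 10,10-ethylenedioxy-4β-hydroxydaucan-6-one (trans-fused, 1β-methyl, 5α-H, 4α-isopropyl) | O=C1CC(C)CC2(OCCO2)[C@]3(C)CC[C@](O)(C(C)C)[C@@H]13 | intermediate
18 | 10,10-ethylenedioxydaucane-4β,6α-diol | O[C@@H]1CC(C)CC2(OCCO2)[C@]3(C)CC[C@](O)(C(C)C)[C@@H]13 | intermediate
19 | 4β,6α-dihydroxydaucan-10-one | O[C@@H]1CC(C)CC(=O)[C@]2(C)CC[C@](O)(C(C)C)[C@@H]12 | intermediate
20 | 4β,6α,10-tris(trimethylsilyloxy)dauc-9-ene | C[Si](C)(C)O[C@@H]1CC(C)C=C(O[Si](C)(C)C)[C@]2(C)CC[C@](O[Si](C)(C)C)(C(C)C)[C@@H]12 | intermediate
21 | 4β,6α-bis(trimethylsilyloxy)dauc-8-en-10-one | C[Si](C)(C)O[C@@H]1CC(C)=CC(=O)[C@]2(C)CC[C@](O[Si](C)(C)C)(C(C)C)[C@@H]12 | intermediate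
22 | 4β,6α-dihydroxydauc-8-en-10-one | O[C@@H]1CC(C)=CC(=O)[C@]2(C)CC[C@](O)(C(C)C)[C@@H]12 | intermediate
23 | 4β,6α,8α,9α-tetrahydroxydaucan-10-one (8β-methyl) | O[C@@H]1C[C@](C)(O)[C@H](O)C(=O)[C@]2(C)CC[C@](O)(C(C)C)[C@@H]12 | intermediate
24 | 4β,6α-dihydroxy-8α,9α-(isopropylidenedioxy)daucan-10-one | O[C@@H]1C[C@]2(C)OC(C)(C)O[C@@H]2C(=O)[C@]3(C)CC[C@](O)(C(C)C)[C@@H]13 | intermediate
25 | 8α,9α-(isopropylidenedioxy)daucane-4β,6α,10α-triol | O[C@@H]1C[C@]2(C)OC(C)(C)O[C@@H]2[C@H](O)[C@]3(C)CC[C@](O)(C(C)C)[C@@H]13 | intermediate
26 | angelic acid ((Z)-2-methylbut-2-enoic acid) | C/C=C(/C)C(=O)O | starting material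
27 | angelic 2,4,6-trichlorobenzoic anhydride | C/C=C(/C)C(=O)OC(=O)c1c(Cl)cc(Cl)cc1Cl | intermediate
28 | 6α,10α-bis(angeloyloxy)-8α,9α-(isopropylidenedioxy)daucan-4β-ol | C/C=C(/C)C(=O)O[C@@H]1C[C@]2(C)OC(C)(C)O[C@@H]2[C@H](OC(=O)/C(C)=C\C)[C@]3(C)CC[C@](O)(C(C)C)[C@@H]13 | intermediate
29 | 6α,10α-bis(angeloyloxy)daucane-4β,8α,9α-triol (CNP0194216.1) | C/C=C(/C)C(=O)O[C@@H]1C[C@](C)(O)[C@H](O)[C@H](OC(=O)/C(C)=C\C)[C@]2(C)CC[C@](O)(C(C)C)[C@@H]12 | target

**Step count**

Total step count: 19. Longest linear sequence: 19 steps (1 to 29; compounds 3, 11 and 26 are bought and enter directly).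

**Steps most likely to fail**

Step 10 (proposed new method). Two processes may defeat it. In the ordinary half-chair of the epoxide-bearing ring it is the C6–C7 bond, not the C1–C6 bond, that lies anti to the C5–O bond, so the C7 methylene may migrate unless the chelate reorganises the ring. Alternatively the epoxide may ionise at the tertiary C4–O bond, followed by hydride shift or chloride capture. The fallback replaces the epoxide by an equatorial sulfonate, which is anti to the ring-fusion bond and can only leave from C5. It uses the established pinacol-type rearrangement of vicinal diol monosulfonates, by which decalins are converted into hydroazulenones.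

It sets out from allylic alcohol 13. Hydroxyl-directed syn-dihydroxylation with OsO4 and TMEDA (CH2Cl2, −78 °C) on the β face would give the osmate ester F1, cleaved with aqueous Na2SO3 to the all-cis 4aβ,5β,6β-triol F2. The only secondary hydroxyl would be mesylated (MsCl, Et3N, CH2Cl2, 0 °C) to the 5β-mesylate F3. Et3Al (CH2Cl2, −78 °C) would then form the aluminium alkoxides and drive the 1,2-shift of the ring-fusion carbon anti to the departing mesylate, with the same inversion at C5 and retention at C4 as in step 10. The route is rejoined at aldol 17. Because all three oxygens are cis, neither flanking alkoxide can close an epoxide. The second tertiary hydroxyl (on daucane C4) could in principle drive a shift of C3, but the quaternary C1 is expected to migrate in preference.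

Step 7. Zerovalent palladium may ionise the allylic epoxide of triflate 10 or of product 12 to a π-allyl alkoxide, and β-hydride elimination with reinsertion may scramble the isopropyl group to n-propyl. The fallback avoids palladium and forms the ring–isopropyl bond by carbonyl addition.

It sets out from epoxy ketone 8. iPrMgCl with CeCl3 (THF, −78 °C) would add to the C6 carbonyl to give the tertiary epoxy carbinol F4 (either C6 epimer serves). Dehydration with the Burgess reagent (toluene, 50 °C) would give vinyl epoxide 12 together with its exocyclic isopropylidene isomer F5. Both are allylic epoxides, and the SmI2 reduction of step 8 places hydrogen on the remote alkene terminus of either (C7 or the isopropylidene carbon), so the mixture converges on allylic alcohol 13, where the route is rejoined.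

Step 18. Acylation of the neopentyl-like C10 hydroxyl may stay incomplete at a temperature low enough to prevent Z to E isomerisation of the angeloyl unit to the tigloyl unit, which would leave a mono-ester. The fallback forms the ester bonds first and builds the Z-alkenes afterwards.

It sets out from triol 25. Both secondary hydroxyls would be acylated with two equivalents of 2-[bis(2,2,2-trifluoroethoxy)phosphoryl]propanoic acid (DCC, DMAP, CH2Cl2, rt) to the bis-phosphonate F6. A twofold Still–Gennari olefination with acetaldehyde (KN(SiMe3)2, 18-crown-6, THF, −78 °C) would then form both (Z)-2-methylbut-2-enoates in place, and the route is rejoined at bis-angelate 28.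

Further compounds
F1 | step 10 | osmate ester of the 5β,6β-diol of 13 (TMEDA complex) | CC1C[C@@]2(O)[C@@H]3O[Os](=O)(=O)O[C@]3(C(C)C)CC[C@@]2(C)C4(C1)OCCO4.CN(C)CCN(C)C
F2 | step 10 | all-cis 1,1-ethylenedioxy-6α-isopropyl-3,8aβ-dimethyldecalin-4aβ,5β,6β-triol | CC1C[C@@]2(O)[C@H](O)[C@@](O)(C(C)C)CC[C@@]2(C)C3(C1)OCCO3
F3 | step 10 | 5β-methanesulfonate of triol F2 | CC1C[C@@]2(O)[C@H](OS(C)(=O)=O)[C@@](O)(C(C)C)CC[C@@]2(C)C3(C1)OCCO3
F4 | step 7 | 4aβ,5β-epoxy-1,1-ethylenedioxy-6-isopropyl-3,8aβ-dimethyldecalin-6-ol (C6 configuration not specified) | CC1C[C@]23O[C@@H]3C(O)(C(C)C)CC[C@@]2(C)C4(C1)OCCO4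
F5 | step 7 | 4aβ,5β-epoxy-1,1-ethylenedioxy-6-isopropylidene-3,8aβ-dimethyldecalin | CC1C[C@]23O[C@@H]3C(=C(C)C)CC[C@@]2(C)C4(C1)OCCO4
F6 | step 18 | 6α,10α-bis{2-[bis(2,2,2-trifluoroethoxy)phosphoryl]propanoyloxy}-8α,9α-(isopropylidenedioxy)daucan-4β-ol | CC(C(=O)O[C@@H]1C[C@]2(C)OC(C)(C)O[C@@H]2[C@H](OC(=O)C(C)P(=O)(OCC(F)(F)F)OCC(F)(F)F)[C@]3(C)CC[C@](O)(C(C)C)[C@@H]13)P(=O)(OCC(F)(F)F)OCC(F)(F)F
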